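The ratio ρ of two times, the moment asked about over the lag of target, is the number to reckon for this flask.

| flask | starting material | second substrate | protic impurity | free catalyst | remark |
|---|---|---|---|---|---|
| Saturday's | 0.16 M | 1 equiv | 0.0080 M | 1.1 mol% | run made earlier |
| Friday's | 0.16 M | 1 equiv | 0.032 M | 1.1 mol% | run made earlier |
| flask | 0.16 M | 1.00 equiv | 0.0160 M | 1.1 mol% |  |

- Saturday's (time / d: target / %, starting material / %): 0.208: 0.4, 95.5; 0.625: 1.3, 92.6; 1.04: 2.8, 88.9; 1.67: 9.7, 85.8; 2.50: 20.4, 74.5
- Friday's (time / d: target / %, starting material / %): 0.208: 0.1, 91.1; 0.333: 2.9, 85.3; 0.625: 2.0, 81.3; 1.25: 6.7, 76.0; 2.50: 18.5, 63.0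

(readings scatter by 1 percentage point)

* apparent order in second substrate when 30 % of the starting material are converted (percent change of the rate of making target for one percent more second substrate charged)

- what was read earlier has a scatter of 1 percentage point, one standard deviation
- no earlier run changes the charge of second substrate; that part of a forecast is a guess

Read the two runs column against column. At 2.50 d, starting material lost minus target stands at 5.10 % on Saturday and 18.5 % on Friday, close to impurity over starting material in those charges, 5.00 % and 20.0 %. So the impurity takes about its own amount of starting material. The new flask then loses 10.0 % that way, and 30 % conversion needs 20.0 % of target, which both runs held near 2.50 d (20.4 % and 18.5 %).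

The target column shows the lag. The line through the last two target readings meets zero at 0.918 d on Saturday and 0.540 d on Friday. Friday's run held 4.00 times Saturday's impurity, yet its lag reads shorter, so this reckoning does not put the lag on the impurity. Second substrate, charged alike in both runs, remains the suspect: a competitor for free catalyst (competitive inhibition), consumed during the lag.

Taking Saturday's lag, the longer, as its time constant, the clock ratio ρ, moment over lag, is 2.72, and exp(−ρ) puts the estimated share of second substrate remaining at 6.56 %. This reckoning therefore commits to an order near 0, slightly below it if anything.

The forecast differs: 0.7, within 0.1 to 1.1, on the ground that “A bimolecular catalytic step suggests about 1, and partial catalyst saturation by the second substrate would lower it.”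

The flask gives −0.067, lower than the forecast's low end.

    starting material + free catalyst ⇌ catalyst intermediate A (K = 7.80 M⁻¹, k = 0.00470 M⁻¹ s⁻¹)
    catalyst intermediate A → free catalyst + target (k = 4.39 × 10⁻⁴ s⁻¹)
    second substrate + free catalyst ⇌ catalyst intermediate B (K = 45.5 M⁻¹, k = 0.222 M⁻¹ s⁻¹)
    catalyst intermediate B → free catalyst + second product (k = 8.42 × 10⁻⁴ s⁻¹)
    starting material + protic impurity → quenched substrate (k = 2.65 × 10⁻⁴ M⁻¹ s⁻¹)

In these equations second product and target stand on separate paths, through catalyst intermediate B and catalyst intermediate A. The asked conversion stood at 2.52 d, where ρ, taken with the same lag, is 2.75. At the marked time 2.00 d, ρ is 2.18 and exp(−ρ) gives 11.3 %, while the flask held 7.4 % of its second substrate unbound.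

All runs are calculated on assumed constants; the scatter is artificial.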